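**Retrosynthetic overview**

1. Target 13 ⇐ oxirane closure by the C1 oxygen onto C6 (bromide 12, second inversion) ⇐ C6 bromination with inversion of diol 11 ⇐ C3 benzoylation of triol 10 ⇐ O–O reduction of endoperoxide 9.
2. The strategy rests on one feature of the cyclohexene ring: the C3–O bond (benzoate) and the C6–O bond (oxirane) are cis-1,4 across the C4=C5 double bond. Both bonds are disconnected together, back to singlet oxygen and the C3=C4–C5=C6 diene of 8.
3. Diene 8 ⇐ Mitsunobu inversion at C2 with acetic acid 7 ⇐ C7 monobenzoate 6 ⇐ triol 4 ⇐ methyl ester 3 ⇐ diol acid 2 ⇐ enzymatic ipso,ortho-cis-dihydroxylation of benzoic acid 1, which sets C1 and C2.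
4. Ring order: carbocycle (the arene ring of 1), then the 1,2-dioxine ring of the 2,3-dioxabicyclo[2.2.2]octene (step 6, reopened in step 7), then the oxirane (step 10).

Key step: step 6

Remark on numbering: ring atoms are numbered as in the target core. C1 is the fully substituted carbon bearing the exocyclic C7H2, C2 the acetate carbon, C3 the benzoate carbon, C4=C5 the alkene, C6 the second oxirane carbon. "Upper face" means the face of the C1 oxygen. All descriptors refer to this numbering.

Assumption: the benzoate 1,2-dioxygenase of Ralstonia eutropha B9 is taken to deliver the (1S,2R) cis-diol acid, which is the enantiomer that maps onto the target.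

**Route**

Step 1
Reactants: 1 benzoic acid
Product: 2 (1S,2R)-1,2-dihydroxycyclohexa-3,5-diene-1-carboxylic acid (C1–OH and C2–OH cis)
Conditions: Ralstonia eutropha B9 whole cells (benzoate 1,2-dioxygenase, diol dehydrogenase blocked), air, fructose, phosphate buffer pH 7, 30 °C; then pH 3, EtOAc extraction
Reagents that add atoms: dioxygen, O=O
Why: Enzymatic arene cis-dihydroxylation by a non-heme iron dioxygenase delivers both atoms of one O2 suprafacially to the ipso and ortho carbons inside the chiral active site, which sets C1 (S) and C2 (R) cis in one event, while the blocked dehydrogenase prevents rearomatisation and the NADH is regenerated by the cells.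

Step 2
Reactants: 2 (1S,2R)-1,2-dihydroxycyclohexa-3,5-diene-1-carboxylic acid
Product: 3 methyl (1S,2R)-1,2-dihydroxycyclohexa-3,5-diene-1-carboxylate
Conditions: TMSCHN2, MeOH/toluene, 0 °C
Reagents that add atoms: trimethylsilyldiazomethane, C[Si](C)(C)C=[N+]=[N-]
Why: Methyl esterification of a carboxylic acid with trimethylsilyldiazomethane in methanol is neutral and cold, so the acid-labile dienediol is not dehydrated and neither stereocentre is touched.

Step 3
Reactants: 3 methyl (1S,2R)-1,2-dihydroxycyclohexa-3,5-diene-1-carboxylate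
Product: 4 (1R,2R)-1-(hydroxymethyl)cyclohexa-3,5-diene-1,2-diol (same spatial arrangement as 3; the C1 descriptor changes by priority only)
Conditions: LiAlH4, THF, 0 °C; Na2SO4·10H2O quench, filtration
Reagents that add atoms: none
Why: Hydride reduction of an ester to the primary alcohol with LiAlH4 proceeds in a basic aluminate medium and, with a non-acidic quench, should leave the diene, the diol and both stereocentres intact.

Step 4
Reactants: 4 (1R,2R)-1-(hydroxymethyl)cyclohexa-3,5-diene-1,2-diol; 5 benzoyl chloride
Product: 6 (1R,2R)-1-(benzoyloxymethyl)cyclohexa-3,5-diene-1,2-diol (C7 monobenzoate, cis-diol)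
Conditions: BzCl (1.05 equiv), 2,4,6-collidine, CH2Cl2, −40 °C
Reagents that add atoms: benzoyl chloride (5), O=C(Cl)c1ccccc1
Why: Selective acylation with an acid chloride and a hindered pyridine base at low temperature should take the primary C7 hydroxyl in preference to the hindered secondary C2 and the tertiary C1 hydroxyl, with no stereocentre affected.

Step 5
Reactants: 6 (1R,2R)-1-(benzoyloxymethyl)cyclohexa-3,5-diene-1,2-diol; 7 acetic acid
Product: 8 (1R,2S)-2-acetoxy-1-(benzoyloxymethyl)cyclohexa-3,5-dien-1-ol (C1–OH on the upper face; C2–OAc and C7 on the lower face)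
Conditions: AcOH, PPh3, DIAD, THF, 0 °C
Reagents that add atoms: acetic acid (7), CC(O)=O
Why: In this Mitsunobu esterification only the secondary C2 hydroxyl forms a reactive oxyphosphonium ion (the tertiary C1 hydroxyl is inert and, being cis, cannot displace it as an oxirane), and acetate displaces it by SN2 with inversion, which places the C2 acetate trans to the C1 hydroxyl; C1 carries no hydrogen, so direct elimination to an arene is not open.

Step 6
Reactants: 8 (1R,2S)-2-acetoxy-1-(benzoyloxymethyl)cyclohexa-3,5-dien-1-ol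
Product: 9 (1R,2S,3R,6S)-2-acetoxy-1-(benzoyloxymethyl)-3,6-epidioxycyclohex-4-en-1-ol (a 2,3-dioxabicyclo[2.2.2]oct-5-ene; peroxide bridge on the upper face, syn to C1–OH and anti to C2–OAc)
Conditions: O2 (1 atm), 5,10,15,20-tetraphenylporphyrin (1 mol %), white LED, CH2Cl2, −20 °C
Reagents that add atoms: dioxygen, O=O
Why: Photosensitised singlet oxygen adds as the 2π partner across C3 and C6 of the s-cis diene held in the six-membered ring in a concerted suprafacial [4+2] cycloaddition, the known endoperoxidation of cyclohexa-1,3-dienes and of arene cis-dihydrodiol derivatives. The 1,2-dioxine ring (C3–O–O–C6 with C4=C5) closes by intermolecular cycloaddition, both C–O bonds forming in one event, which turns the carbocycle into the 2,3-dioxabicyclo[2.2.2]oct-5-ene. C3 and C6 are set together, with both oxygens on one face by suprafaciality, and that face is chosen by the resident C1 and C2 centres: the upper face carries only the C1 hydroxyl and the C2 hydrogen, whereas the lower face carries the C7 benzoyloxymethyl group and the allylic C2 acetate, which shield it sterically and repel the electrophilic oxygen. The free tertiary C1 hydroxyl can also hydrogen-bond to the incoming oxygen in the non-polar solvent, so steric and directing effects point the same way. The step needs this facial selectivity together with [4+2] rather than ene reactivity, which the cisoid ring diene favours, and the neutral, cold conditions should keep the dienol from aromatising.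

Step 7
Reactants: 9 (1R,2S,3R,6S)-2-acetoxy-1-(benzoyloxymethyl)-3,6-epidioxycyclohex-4-en-1-ol
Product: 10 (1S,2S,3R,6S)-2-acetoxy-1-(benzoyloxymethyl)cyclohex-4-ene-1,3,6-triol (C1, C3 and C6 hydroxyls all on the upper face)
Conditions: thiourea (1.2 equiv), MeOH (reagent grade), 0 °C → rt
Reagents that add atoms: none
Why: Thiourea reduction of a bicyclic endoperoxide cleaves only the O–O bond, so both C–O bonds and the cis-1,4 configuration at C3 and C6 are retained, and the neutral medium spares the esters and avoids the base-induced Kornblum–DeLaMare rearrangement.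

Step 8
Reactants: 10 (1S,2S,3R,6S)-2-acetoxy-1-(benzoyloxymethyl)cyclohex-4-ene-1,3,6-triol; 5 benzoyl chloride
Product: 11 (1S,2S,3R,6S)-2-acetoxy-3-benzoyloxy-1-(benzoyloxymethyl)cyclohex-4-ene-1,6-diol
Conditions: BzCl (1.05 equiv), pyridine, CH2Cl2, −40 → −20 °C
Reagents that add atoms: benzoyl chloride (5), O=C(Cl)c1ccccc1
Why: Regioselective acylation should take the C3 hydroxyl, which sits next to a CH(OAc) carbon, over the C6 hydroxyl, which is neopentyl-like beside the fully substituted C1, and over the tertiary C1 hydroxyl, with retention at every centre.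

Step 9
Reactants: 11 (1S,2S,3R,6S)-2-acetoxy-3-benzoyloxy-1-(benzoyloxymethyl)cyclohex-4-ene-1,6-diol
Product: 12 (1R,2S,3R,6R)-2-acetoxy-3-benzoyloxy-1-(benzoyloxymethyl)-6-bromocyclohex-4-en-1-ol (bromine on the lower face, trans to C1–OH)
Conditions: CBr4, PPh3, CH2Cl2, 0 °C
Reagents that add atoms: tetrabromomethane, BrC(Br)(Br)Br
Why: In this Appel reaction only the secondary allylic C6 hydroxyl becomes an oxyphosphonium ion (the tertiary C1 hydroxyl is inert and, being cis, cannot close an oxirane), and bromide displaces it from the opposite face by SN2, which inverts C6.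

Step 10
Reactants: 12 (1R,2S,3R,6R)-2-acetoxy-3-benzoyloxy-1-(benzoyloxymethyl)-6-bromocyclohex-4-en-1-ol
Product: 13 [(1S,2S,3R,6S)-2-acetoxy-3-benzoyloxy-7-oxabicyclo[4.1.0]hept-4-en-1-yl]methyl benzoate (target)
Conditions: Cs2CO3, MeCN, 0 °C → rt
Reagents that add atoms: none
Why: Base-induced halohydrin cyclisation (intramolecular Williamson reaction, 3-exo-tet) lets the C1 alkoxide attack C6 anti to bromide, a second inversion that puts the oxirane oxygen at C6 on the upper face, cis to the C3 benzoate, while the carbonate base in an aprotic solvent should leave the three esters alone.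

**Compound list**

1 | benzoic acid | OC(=O)c1ccccc1 | starting material
2 | (1S,2R)-1,2-dihydroxycyclohexa-3,5-diene-1-carboxylic acid | O[C@@H]1C=CC=C[C@@]1(O)C(O)=O | intermediate
3 | methyl (1S,2R)-1,2-dihydroxycyclohexa-3,5-diene-1-carboxylate | O[C@@H]1C=CC=C[C@@]1(O)C(=O)OC | intermediate
4 | (1R,2R)-1-(hydroxymethyl)cyclohexa-3,5-diene-1,2-diol | O[C@@H]1C=CC=C[C@@]1(O)CO | intermediate
5 | benzoyl chloride | O=C(Cl)c1ccccc1 | starting material
6 | (1R,2R)-1-(benzoyloxymethyl)cyclohexa-3,5-diene-1,2-diol | O[C@@H]1C=CC=C[C@@]1(O)COC(=O)c1ccccc1 | intermediate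
7 | acetic acid | CC(O)=O | starting material
8 | (1R,2S)-2-acetoxy-1-(benzoyloxymethyl)cyclohexa-3,5-dien-1-ol | CC(=O)O[C@H]1C=CC=C[C@@]1(O)COC(=O)c1ccccc1 | intermediate
9 | (1R,2S,3R,6S)-2-acetoxy-1-(benzoyloxymethyl)-3,6-epidioxycyclohex-4-en-1-ol | CC(=O)O[C@H]1[C@H]2C=C[C@H](OO2)[C@@]1(O)COC(=O)c1ccccc1 | intermediate
10 | (1S,2S,3R,6S)-2-acetoxy-1-(benzoyloxymethyl)cyclohex-4-ene-1,3,6-triol | CC(=O)O[C@H]1[C@H](O)C=C[C@H](O)[C@@]1(O)COC(=O)c1ccccc1 | intermediate
11 | (1S,2S,3R,6S)-2-acetoxy-3-benzoyloxy-1-(benzoyloxymethyl)cyclohex-4-ene-1,6-diol | CC(=O)O[C@H]1[C@H](OC(=O)c2ccccc2)C=C[C@H](O)[C@@]1(O)COC(=O)c1ccccc1 | intermediate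
12 | (1R,2S,3R,6R)-2-acetoxy-3-benzoyloxy-1-(benzoyloxymethyl)-6-bromocyclohex-4-en-1-ol | CC(=O)O[C@H]1[C@H](OC(=O)c2ccccc2)C=C[C@@H](Br)[C@@]1(O)COC(=O)c1ccccc1 | intermediate
13 | [(1S,2S,3R,6S)-2-acetoxy-3-benzoyloxy-7-oxabicyclo[4.1.0]hept-4-en-1-yl]methyl benzoate | CC(=O)O[C@H]1[C@H](OC(=O)c2ccccc2)C=C[C@@H]2O[C@@]21COC(=O)c1ccccc1 | target

**Step count**

Total steps: 10. Longest linear sequence: 10 steps (1 → 13).

**Steps most likely to fail**

Step 6 (photooxygenation). Singlet oxygen may attack the lower face as well, giving poor facial selectivity, or the dienol may lose water and aromatise during irradiation. The fallback sets out from 8 and replaces the cycloaddition by a directed epoxidation followed by a 1,4-opening. Peracid epoxidation (mCPBA, NaHCO3, CH2Cl2, 0 °C), directed by hydrogen bonding to the C1 hydroxyl, should epoxidise the adjacent C5=C6 bond on the upper face to give the vinyl oxirane (1R,2S,5S,6S)-2-acetoxy-1-(benzoyloxymethyl)-5,6-epoxycyclohex-3-en-1-ol F1. Pd(PPh3)4 (zerovalent palladium, catalytic) with benzoic acid 1 in THF at 0 °C should then ionise the allylic C5–O bond with inversion and deliver benzoate to C3 anti to palladium (Tsuji–Trost 1,4-addition, net cis). This gives the C3 benzoate with the C6 hydroxyl on the upper face, and the route is rejoined at 11, with steps 6 to 8 bypassed.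

Step 9 (bromination with inversion). Several processes could erode regio- and stereocontrol at C6:
- bromide may attack C4 in an SN2' sense;
- the C7 benzoate carbonyl may participate at C6;
- the allylic bromide may be epimerised by bromide ion;
- the cis C1 hydroxyl may tie up phosphorus as a cyclic phosphorane and stall the reaction.

The fallback sets out from 11 and inverts C6 by oxidation and reduction instead of substitution. Dess–Martin periodinane (NaHCO3, CH2Cl2, 0 °C) should oxidise only the secondary allylic hydroxyl to the enone (1R,2S,3R)-2-acetoxy-3-benzoyloxy-1-(benzoyloxymethyl)-1-hydroxycyclohex-4-en-6-one F2. Me4NBH(OAc)3 (MeCN/AcOH, −20 °C), bound to the C1 hydroxyl, should deliver hydride to the upper face of the carbonyl and give the trans-diol (1S,2S,3R,6R)-2-acetoxy-3-benzoyloxy-1-(benzoyloxymethyl)cyclohex-4-ene-1,6-diol F3. MsCl/Et3N (CH2Cl2, −20 °C) should sulfonylate only the secondary hydroxyl to give the mesylate (1R,2S,3R,6R)-2-acetoxy-3-benzoyloxy-1-(benzoyloxymethyl)-1-hydroxycyclohex-4-en-6-yl methanesulfonate F4. DBU (CH2Cl2, 0 °C) then closes the oxirane by attack of the C1 oxygen anti to the mesylate, and the route is rejoined at the target 13.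

Step 5 (Mitsunobu inversion). The dienylic oxyphosphonium ion may be captured by SN2' attack or may ionise to a cyclohexadienyl cation. Activation could also fall on the tertiary C1 oxygen, or the C7 benzoate could participate. Any of these would lead to loss of configuration at C2 or to aromatisation. The fallback sets out from 3 and moves the inversion to the ester stage, where the C1 ester disfavours ionisation and no C7 benzoate is present. Mitsunobu reaction with 4-nitrobenzoic acid (PPh3, DIAD, THF, 0 °C) should give methyl (1S,2S)-1-hydroxy-2-(4-nitrobenzoyloxy)cyclohexa-3,5-diene-1-carboxylate F5. LiBH4 (THF/MeOH, 0 °C) reduces both esters to the trans-triol (1R,2S)-1-(hydroxymethyl)cyclohexa-3,5-diene-1,2-diol F6. Benzoyl chloride 5 with 2,4,6-collidine (CH2Cl2, −40 °C) acylates the primary hydroxyl to give (1R,2S)-1-(benzoyloxymethyl)cyclohexa-3,5-diene-1,2-diol F7. Ac2O/pyridine (0 °C) acetylates the secondary C2 hydroxyl and not the tertiary one, and the route is rejoined at 8.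

**Further compounds**

F1 | step 6 | (1R,2S,5S,6S)-2-acetoxy-1-(benzoyloxymethyl)-5,6-epoxycyclohex-3-en-1-ol | CC(=O)O[C@H]1C=C[C@@H]2O[C@@H]2[C@@]1(O)COC(=O)c1ccccc1
F2 | step 9 | (1R,2S,3R)-2-acetoxy-3-benzoyloxy-1-(benzoyloxymethyl)-1-hydroxycyclohex-4-en-6-one | CC(=O)O[C@H]1[C@H](OC(=O)c2ccccc2)C=CC(=O)[C@@]1(O)COC(=O)c1ccccc1
F3 | step 9 | (1S,2S,3R,6R)-2-acetoxy-3-benzoyloxy-1-(benzoyloxymethyl)cyclohex-4-ene-1,6-diol | CC(=O)O[C@H]1[C@H](OC(=O)c2ccccc2)C=C[C@@H](O)[C@@]1(O)COC(=O)c1ccccc1
F4 | step 9 | (1R,2S,3R,6R)-2-acetoxy-3-benzoyloxy-1-(benzoyloxymethyl)-1-hydroxycyclohex-4-en-6-yl methanesulfonate | CC(=O)O[C@H]1[C@H](OC(=O)c2ccccc2)C=C[C@@H](OS(C)(=O)=O)[C@@]1(O)COC(=O)c1ccccc1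
F5 | step 5 | methyl (1S,2S)-1-hydroxy-2-(4-nitrobenzoyloxy)cyclohexa-3,5-diene-1-carboxylate | O=C(O[C@H]1C=CC=C[C@@]1(O)C(=O)OC)c1ccc(cc1)[N+](=O)[O-]
F6 | step 5 | (1R,2S)-1-(hydroxymethyl)cyclohexa-3,5-diene-1,2-diol | O[C@H]1C=CC=C[C@@]1(O)CO
F7 | step 5 | (1R,2S)-1-(benzoyloxymethyl)cyclohexa-3,5-diene-1,2-diol | O[C@H]1C=CC=C[C@@]1(O)COC(=O)c1ccccc1
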